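The numbers come from no measurement; the rest is arithmetic.

I counted J first.

- north-east: D 0.050 M; E 1 mol%; J 0.32 mM; time 1.5 h
- east: D 0.050 M; E 1 mol%; J 0.32 mM; time 2.0 h

    G + Q ⇌ D + Q, rate k1*[Q]*[G] forward; the back reaction follows from the equilibrium constant (k1 = 0.699 /M/s)
    D + Q ⇌ X + Q, rate k2*[D]*[Q] forward; the back reaction follows from the equilibrium constant (K2 = 0.398, k2 = 0.342 /M/s)
    E → Q (k3 = 2.55 × 10⁻⁴ /s)
    Q + J → Q.J (k4 = 555 /M/s)
    X + Q ⇌ G + Q, rate k5*[Q]*[X] forward; the back reaction follows from the equilibrium constant (K5 = 16.1, k5 = 2.70 /M/s)

- which of the two there is more of at the end, north-east (G / X)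
- which of the two there is more of at the end, east (G / X)
- final X, as a percentage of the D charged, in north-east
- final X, as a percentage of the D charged, in east

The fastest rung was capture. J held a free Q to a pseudo-first-order lifetime of 5.63 s, far shorter than the 1.09 h lifetime of E, whose half-life is 0.76 h. So I expected [Q] to stay very low while J lasted, with the release from E setting the pace. The next rung was the count. The two recipes charge E at 0.500 mM and J at 0.32 mM, so J is the limiting reagent of the capture, at 64.0% of E. That gave me the breakthrough time 1.11 h, the moment when the Q released from E has matched the J charged. It falls before the end in north-east and in east.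

The slowest rung came after it. By my count, free [Q] reached 0.0538 mM at the end in north-east and 0.100 mM in east. The reverse of G + Q ⇌ D + Q turns D into G with the constant 4.48 /M/s, which is 13.1 times k2. I therefore put G ahead of X in both flasks. Taking k2 times the integral of [Q] after the breakthrough time gave X of about 1.36% in north-east. The same count gave 6.21% in east, but it holds [D] at its charge and lets no X leave, so I took it as a rough figure for east.

The forecast put X ahead in north-east and G ahead in east, with X at 1.5% and 4.4%, holding that “the D→X→G cycle is still early”. We parted on north-east, where I had G.

North-east ended with X at 1.41% and G at 18.8%, east with X at 3.79% and G at 52.8%. At 0.750 h in north-east, Q stood at 0.313% of the catalyst charged, with 22.7% of J remaining. Past the breakthrough time, north-east had 0.387 h and east 0.887 h. A neighbour of east with 0.085 M of D and J at 0.00376 equiv has a breakthrough time of 0.515 h, and at 2.00 h it held D at 12.9%, X at 5.12% and G at 82.0%.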